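**Retrosynthetic overview**

1. The diacetate is traced back to the 15,17-diol and then to a C17 ester conjugated with C7=C8. That enoate comes from a 7-oxo-8-ester (β-keto ester) through its enol triflate. The C12–C16 end of the side chain is joined by Wittig olefination of a C11 phosphonium group with a five-carbon lactol, and the C11=C12 bond is hydrogenated together with C5=C6.
2. Key disconnection: ring B is opened at C5–C6 and C8–C9. A [3+3] Michael/Horner–Wadsworth–Emmons annulation joins a C6–C7–C8(–C17) unit (a 4-phosphonoacetoacetate) to a ring A piece that carries the C5 ketone and, across quaternary C10, a C9=C11 alkenylphosphonium acceptor.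
3. Enabling feature: in ring B the C7=C8 double bond carries the oxygenated C17 on C8 and lies between C6 and C9. With C7 raised to a ketone, C8 and C6 become the two nucleophilic carbons of a β-keto ester, while C5 (a non-enolisable ring A ketone) and C9 are 1,3-electrophiles on either side of C10. The phosphonium group that activates C9 stays on C11 and later builds the side chain.
4. The ring A piece comes from 2,2,6-trimethylcyclohexanone by Pd-catalysed decarboxylative asymmetric allylation (sets C10); the allyl group is cut down to the C9 aldehyde and extended to the alkenylphosphonium salt.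
5. Ring order: ring A is bought, ring B is closed in the key step. Stereocentres: C10 (allylation), C9 (key step), C13 (asymmetric hydrogenation of a lactone), C5 (hydrogenation of the enone).

Key step: step 7

Remark on naming: bicyclic compounds carry labdane numbering (ring A = C1–C5 and C10; ring B = C5–C10; C17 on C8, C18/C19 on C4, C20 on C10, side chain C11–C16 on C9); α is the face opposite to C20.

Assumption: phosphonate 13 is taken as a catalogue compound, and in step 8 the BINAP antipode that gives (R)-18 is used once the sense of induction has been checked.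

**Step 1**
Reactants: 1 2,2,6-trimethylcyclohexan-1-one (racemic); 2 allyl chloroformate
Product: 4 prop-2-enyl 2,6,6-trimethylcyclohex-1-en-1-yl carbonate, via lithium enolate 3 (not isolated)
Conditions: LiN(SiMe3)2, THF, 0 °C; then 2, −78 → 25 °C
Reagents that add atoms: none
Why: The ketone has a single enolisable position, so its tetrasubstituted lithium enolate forms cleanly and is O-acylated by the chloroformate (enol carbonate formation); no stereocentre is involved.

**Step 2**
Reactants: 4 prop-2-enyl 2,6,6-trimethylcyclohex-1-en-1-yl carbonate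
Product: 5 (2R)-2,6,6-trimethyl-2-(prop-2-enyl)cyclohexan-1-one
Conditions: Pd2(dba)3 (2.5 mol %), (R)-t-Bu-PHOX (6 mol %), THF, 25 °C
Reagents that add atoms: none
Why: Decarboxylative asymmetric allylic alkylation (Tsuji allylation) on its standard substrate class: zerovalent palladium ionises the allyl carbonate, CO2 is lost, and the enolate/allyl pair recombines at C10 under control of the PHOX ligand, whose (R) antipode is chosen to give the (R) quaternary centre.

**Step 3**
Reactants: 5 (2R)-2,6,6-trimethyl-2-(prop-2-enyl)cyclohexan-1-one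
Product: 6 (2R)-2,6,6-trimethyl-2-[(E)-prop-1-enyl]cyclohexan-1-one
Conditions: RuHCl(CO)(PPh3)3 (3 mol %), toluene, 80 °C
Reagents that add atoms: none
Why: Ruthenium hydride olefin isomerisation (hydrometalation/β-hydride elimination) moves the terminal double bond one position inward to the more stable (E)-propenyl group; the quaternary centre stops further migration and is not touched.

**Step 4**
Reactants: 6 (2R)-2,6,6-trimethyl-2-[(E)-prop-1-enyl]cyclohexan-1-one
Product: 8 (1R)-1,3,3-trimethyl-2-oxocyclohexane-1-carbaldehyde, via ozonide 7 (not isolated)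
Conditions: O3, CH2Cl2, −78 °C; then Me2S, −78 → 25 °C
Reagents that add atoms: ozone, [O-][O+]=O
Why: Ozonolysis with reductive work-up cuts the propenyl group down to the aldehyde (the future C9); the work-up is neutral, so the non-enolisable β-keto aldehyde should neither epimerise nor lose its formyl group.

**Step 5**
Reactants: 8 (1R)-1,3,3-trimethyl-2-oxocyclohexane-1-carbaldehyde; 9 iodoform
Product: 10 (2R)-2-[(E)-2-iodoethenyl]-2,6,6-trimethylcyclohexan-1-one
Conditions: CrCl2 (6 equiv), THF–dioxane, 0 → 25 °C
Reagents that add atoms: none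
Why: Takai olefination: the geminal dichromium species from CHI3 and CrCl2 adds to the aldehyde and eliminates to the (E)-vinyl iodide, which brings in C11; the reagent is non-basic and should leave the hindered ketone alone.

**Step 6**
Reactants: 10 (2R)-2-[(E)-2-iodoethenyl]-2,6,6-trimethylcyclohexan-1-one; 11 triphenylphosphine
Product: 12 triphenyl{(E)-2-[(1R)-1,3,3-trimethyl-2-oxocyclohexyl]ethenyl}phosphonium iodide
Conditions: Pd(PPh3)4 (3 mol %), toluene, 90 °C
Reagents that add atoms: none
Why: Palladium-catalysed C–P coupling (oxidative addition of the vinyl iodide to zerovalent palladium, then reductive elimination of the phosphonium ion), a known route from vinyl halides to alkenylphosphonium salts that keeps the (E) geometry.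

**Step 7**
Reactants: 12 triphenyl{(E)-2-[(1R)-1,3,3-trimethyl-2-oxocyclohexyl]ethenyl}phosphonium iodide; 13 ethyl 4-(diethoxyphosphoryl)-3-oxobutanoate
Product: 16 ethyl 7-oxido-11-(triphenylphosphonio)-12,13,14,15,16-pentanorlabda-5,7-dien-17-oate (inner salt; 9α-H; 10β-methyl), via sodium enolate 14 (not isolated), via Michael adduct 15 (not isolated)
Conditions: 13, NaH (1.0 equiv), THF–DMF, 0 °C; 12, 0 → 25 °C; then NaH (1.1 equiv), 25 → 60 °C
Reagents that add atoms: none
Why: Proposed new method: the sodium enolate 14 should add through its doubly activated carbon (C8) to the β-carbon (C9) of the alkenylphosphonium ion, the ylide so formed is quenched by internal proton transfer to the phosphonium enolate 15, and the second equivalent of base generates the phosphonate carbanion at C6, which attacks the ring A carbonyl C5 and expels diethyl phosphate (intramolecular Horner–Wadsworth–Emmons olefination). The closest known reactions are the Michael/HWE [3+3] cyclohexenone annulation of 4-phosphonoacetoacetates with enals and enones and the conjugate addition of β-keto ester enolates to vinylphosphonium salts; what is new is that the acceptor carbon and the carbonyl group are held apart by the quaternary C10, so that the phosphonium group is kept on C11. Ring B is closed as a six-membered ring by 6-exo-trig attack of the C6 carbanion on the C5 carbonyl followed by syn elimination of phosphate, and no other ring can form because every ylide/carbonyl pair of 15 would give a four-membered ring and the C5 ketone has no α-hydrogen. The new stereocentre C9 is set in the conjugate addition by the neighbouring quaternary C10: in a Felkin–Anh-type transition state the acyl branch (C5) should lie anti to the incoming enolate, the ring methylene (C1) inside and the methyl group outside, which puts C11 cis to the C10 methyl group (9α-H) as in the target. The step needs site selectivity within 13 (C8 first, C6 second), which the acidity order of the β-keto ester and β-keto phosphonate positions should secure, and the hindered addition at the neopentyl carbon is the reason for choosing a cationic acceptor.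

**Step 8**
Reactants: 17 3-methylideneoxolan-2-one (α-methylene-γ-butyrolactone)
Product: 18 (3R)-3-methyloxolan-2-one
Conditions: H2 (50 atm), Ru(OAc)2[(S)-BINAP] (0.5 mol %), CH2Cl2, 50 °C
Reagents that add atoms: none
Why: Ru–BINAP asymmetric hydrogenation of the exocyclic enoate, a known substrate type, sets the methyl-bearing centre (the future C13) under catalyst control.

**Step 9**
Reactants: 18 (3R)-3-methyloxolan-2-one
Product: 19 (3R)-3-methyloxolan-2-ol (anomer mixture)
Conditions: i-Bu2AlH (1.1 equiv), CH2Cl2, −78 °C; aq. KNaC4H4O6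
Reagents that add atoms: none
Why: Partial reduction of a lactone with i-Bu2AlH stops at the aluminium hemiacetal at low temperature and gives the lactol on work-up; the conditions are non-basic, so the α-centre should be kept.

**Step 10**
Reactants: 16 ethyl 7-oxido-11-(triphenylphosphonio)-12,13,14,15,16-pentanorlabda-5,7-dien-17-oate (inner salt); 19 (3R)-3-methyloxolan-2-ol
Product: 21 ethyl (11Z)-15-hydroxy-7-oxolabda-5,11-dien-17-oate (9α-H; C13 as in 19; C8 epimers and enol), via ylide 20 (not isolated)
Conditions: 16, KN(SiMe3)2 (1.05 equiv), THF, −78 °C; then 19 premixed with KN(SiMe3)2 (1.0 equiv), −78 → 0 °C; aq. NH4Cl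
Reagents that add atoms: none
Why: Wittig olefination of a lactol (masked hydroxy aldehyde) with the non-stabilised ylide 20 joins C11 to C12; the β-keto ester is masked as its enolate, which also blocks retro-Michael loss of the ylide, the alkene geometry is irrelevant, and low temperature should limit enolisation next to C13.

**Step 11**
Reactants: 21 ethyl (11Z)-15-hydroxy-7-oxolabda-5,11-dien-17-oate
Product: 22 ethyl 15-hydroxy-7-oxolabdan-17-oate (5α-H; 9α-H; C8 epimers and enol)
Conditions: H2 (3 atm), Pd/C (10 %), EtOAc, 25 °C
Reagents that add atoms: none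
Why: Heterogeneous hydrogenation saturates the disubstituted side-chain alkene and the enone double bond; hydrogen should reach C5 from the α face, opposite to the axial C10 methyl group, which gives the trans ring fusion (5α-H).

**Step 12**
Reactants: 22 ethyl 15-hydroxy-7-oxolabdan-17-oate
Product: 24 ethyl 15-hydroxy-7-(trifluoromethanesulfonyloxy)labd-7-en-17-oate, via sodium enolate 23 (not isolated)
Conditions: NaH (1.05 equiv), THF, 0 °C; PhNTf2, 0 → 25 °C; aq. NH4Cl
Reagents that add atoms: N-phenylbis(trifluoromethanesulfonimide), O=S(=O)(N(c1ccccc1)S(=O)(=O)C(F)(F)F)C(F)(F)F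
Why: The β-keto ester is by far the most acidic site, so one equivalent of base gives only its enolate, which is O-sulfonylated by the mild triflimide (enol triflate formation); the neutral primary alcohol should not react.

**Step 13**
Reactants: 24 ethyl 15-hydroxy-7-(trifluoromethanesulfonyloxy)labd-7-en-17-oate
Product: 25 ethyl 15-hydroxylabd-7-en-17-oate
Conditions: Pd(OAc)2 (5 mol %), PPh3 (10 mol %), HCO2H, n-Bu3N, DMF, 60 °C
Reagents that add atoms: none
Why: Palladium-catalysed formate reduction of an enol triflate (oxidative addition, formate exchange, loss of CO2, reductive elimination) replaces the triflate by hydrogen and leaves C7=C8 in conjugation with the ester.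

**Step 14**
Reactants: 25 ethyl 15-hydroxylabd-7-en-17-oate
Product: 26 labd-7-ene-15,17-diol
Conditions: i-Bu2AlH (5 equiv), CH2Cl2, −78 → 0 °C; aq. KNaC4H4O6
Reagents that add atoms: none
Why: 1,2-Reduction of the α,β-unsaturated ester with i-Bu2AlH gives the allylic alcohol and does not touch the trisubstituted double bond.

**Step 15**
Reactants: 26 labd-7-ene-15,17-diol
Product: 27 (5S,9R,10S,13S)-labd-7-ene-15,17-diyl diacetate
Conditions: Ac2O, pyridine, DMAP (cat.), CH2Cl2, 25 °C
Reagents that add atoms: acetic anhydride, CC(=O)OC(C)=O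
Why: DMAP-catalysed acetylation of both primary alcohols gives the diacetate; no stereocentre is involved.

**Compound list**

1 | 2,2,6-trimethylcyclohexan-1-one (racemic) | CC1CCCC(C)(C)C1=O | starting material
2 | allyl chloroformate | C=CCOC(Cl)=O | starting material
3 | lithium 2,6,6-trimethylcyclohex-1-en-1-olate | [Li+].[O-]C1=C(C)CCCC1(C)C | intermediate
4 | prop-2-enyl 2,6,6-trimethylcyclohex-1-en-1-yl carbonate | C=CCOC(=O)OC1=C(C)CCCC1(C)C | intermediate
5 | (2R)-2,6,6-trimethyl-2-(prop-2-enyl)cyclohexan-1-one | C=CC[C@@]1(C)CCCC(C)(C)C1=O | intermediate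
6 | (2R)-2,6,6-trimethyl-2-[(E)-prop-1-enyl]cyclohexan-1-one | C/C=C/[C@@]1(C)CCCC(C)(C)C1=O | intermediate
7 | 3-methyl-5-[(1R)-1,3,3-trimethyl-2-oxocyclohexyl]-1,2,4-trioxolane (ozonide, diastereomer mixture) | CC1OOC(O1)[C@@]1(C)CCCC(C)(C)C1=O | intermediate
8 | (1R)-1,3,3-trimethyl-2-oxocyclohexane-1-carbaldehyde | O=C[C@@]1(C)CCCC(C)(C)C1=O | intermediate
9 | iodoform | IC(I)I | starting material
10 | (2R)-2-[(E)-2-iodoethenyl]-2,6,6-trimethylcyclohexan-1-one | I/C=C/[C@@]1(C)CCCC(C)(C)C1=O | intermediate
11 | triphenylphosphine | c1ccccc1P(c1ccccc1)c1ccccc1 | starting material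
12 | triphenyl{(E)-2-[(1R)-1,3,3-trimethyl-2-oxocyclohexyl]ethenyl}phosphonium iodide | [I-].c1ccccc1[P+](c1ccccc1)(c1ccccc1)/C=C/[C@@]1(C)CCCC(C)(C)C1=O | intermediate
13 | ethyl 4-(diethoxyphosphoryl)-3-oxobutanoate | CCOC(=O)CC(=O)CP(=O)(OCC)OCC | starting material
14 | sodium enolate of 13 | [Na+].CCOC(=O)C=C([O-])CP(=O)(OCC)OCC | intermediate
15 | ethyl 6-(diethoxyphosphoryl)-7-oxido-5-oxo-11-(triphenylphosphonio)-5,6-seco-12,13,14,15,16-pentanorlabd-7-en-17-oate (inner salt; C8–C9 bond formed, C9 as in 16) | c1ccccc1[P+](c1ccccc1)(c1ccccc1)C[C@@H](C(C(=O)OCC)=C([O-])CP(=O)(OCC)OCC)[C@@]1(C)CCCC(C)(C)C1=O | intermediate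
16 | ethyl 7-oxido-11-(triphenylphosphonio)-12,13,14,15,16-pentanorlabda-5,7-dien-17-oate (inner salt; 9α-H; 10β-methyl) | c1ccccc1[P+](c1ccccc1)(c1ccccc1)C[C@H]1C(C(=O)OCC)=C([O-])C=C2C(C)(C)CCC[C@]12C | intermediate
17 | 3-methylideneoxolan-2-one | C=C1CCOC1=O | starting material
18 | (3R)-3-methyloxolan-2-one | C[C@@H]1CCOC1=O | intermediate
19 | (3R)-3-methyloxolan-2-ol (anomer mixture) | C[C@@H]1CCOC1O | intermediate
20 | potassium salt of the C11 ylide of 16 | [K+].c1ccccc1P(c1ccccc1)(c1ccccc1)=C[C@H]1C(C(=O)OCC)=C([O-])C=C2C(C)(C)CCC[C@]12C | intermediate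
21 | ethyl (11Z)-15-hydroxy-7-oxolabda-5,11-dien-17-oate (9α-H; C13 as in 19; C8 not defined) | OCC[C@@H](C)/C=C\[C@H]1C(C(=O)OCC)C(=O)C=C2C(C)(C)CCC[C@]12C | intermediate
22 | ethyl 15-hydroxy-7-oxolabdan-17-oate (5α-H; 9α-H; C8 not defined) | OCC[C@@H](C)CC[C@H]1C(C(=O)OCC)C(=O)C[C@H]2C(C)(C)CCC[C@]12C | intermediate
23 | sodium 7-enolate of 22 | [Na+].OCC[C@@H](C)CC[C@H]1C(C(=O)OCC)=C([O-])C[C@H]2C(C)(C)CCC[C@]12C | intermediate
24 | ethyl 15-hydroxy-7-(trifluoromethanesulfonyloxy)labd-7-en-17-oate | OCC[C@@H](C)CC[C@H]1C(C(=O)OCC)=C(OS(=O)(=O)C(F)(F)F)C[C@H]2C(C)(C)CCC[C@]12C | intermediate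
25 | ethyl 15-hydroxylabd-7-en-17-oate | OCC[C@@H](C)CC[C@H]1C(C(=O)OCC)=CC[C@H]2C(C)(C)CCC[C@]12C | intermediate
26 | labd-7-ene-15,17-diol | OCC[C@@H](C)CC[C@H]1C(CO)=CC[C@H]2C(C)(C)CCC[C@]12C | intermediate
27 | (5S,9R,10S,13S)-labd-7-ene-15,17-diyl diacetate | CC(=O)OCC[C@@H](C)CC[C@H]1C(COC(C)=O)=CC[C@H]2C(C)(C)CCC[C@]12C | target

**Step count**

Total step count: 15. Longest linear sequence: 13 steps (steps 1–7 and 10–15).

**Steps most likely to fail**

Step 7 (Proposed new method). The conjugate addition to the neopentyl β-carbon of 12 may be slow and may show poor facial selectivity at C9, so that 16 would be formed as a mixture of C9 epimers. The fallback keeps the bond formation and moves the control of C9 to a reduction. It sets out from 22, which the epimer mixture reaches through steps 10 and 11. Dehydrogenation of the β-keto ester with DDQ (dioxane, 25 → 60 °C), a known reaction of enolised β-dicarbonyl compounds, removes the stereocentre and should give the alkylidene β-keto ester ethyl 15-hydroxy-7-oxolabd-8-en-17-oate F1. Dissolving-metal reduction (Li, NH3–THF, −78 °C, then NH4Cl) should protonate the β-carbon C9 axially from the α face, opposite to the angular methyl group. This returns a single C9 epimer of 22, where the route continues with step 12.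

Step 11. Hydrogen may attack the hindered C5=C6 bond from the β face (cis ring fusion), or the trisubstituted enone may be reduced incompletely. The ring fusion is then set by a dissolving-metal reduction at the dienoate stage. From 21, diimide (p-toluenesulfonyl hydrazide, NaOAc, THF–H2O, 65 °C) saturates only the side-chain double bond and gives ethyl 15-hydroxy-7-oxolabd-5-en-17-oate F2. Enol triflation as in step 12 gives ethyl 15-hydroxy-7-(trifluoromethanesulfonyloxy)labda-5,7-dien-17-oate F3, and formate reduction as in step 13 gives ethyl 15-hydroxylabda-5,7-dien-17-oate F4. Birch-type reduction (Li, NH3, t-BuOH, −78 °C) should add hydrogen at C8 and, axially from the α face, at C5 to give ethyl 15-hydroxylabd-6-en-17-oate F5. NaOEt in EtOH then moves the double bond into conjugation, and the route is rejoined at 25.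

Step 12. Sulfonylation of the free C15 hydroxyl may compete, and O-triflation of the hindered enolate may be slow. The C7 oxygen is then removed by reduction and β-elimination instead. From 22, NaBH4 (EtOH, 0 °C) gives ethyl 7,15-dihydroxylabdan-17-oate F6, and Ac2O with pyridine and DMAP gives ethyl 7,15-diacetoxylabdan-17-oate F7. DBU (toluene, 80 °C) eliminates only the acetate that is β to the ester (E1cB) and gives ethyl 15-acetoxylabd-7-en-17-oate F8. Reduction with i-Bu2AlH as in step 14 cleaves both ester groups and rejoins the route at 26.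

**Further compounds**

F1 | step 7 | ethyl 15-hydroxy-7-oxolabd-8-en-17-oate (5α-H; 10β-methyl) | OCC[C@@H](C)CCC1=C(C(=O)OCC)C(=O)C[C@H]2C(C)(C)CCC[C@]12C
F2 | step 11 | ethyl 15-hydroxy-7-oxolabd-5-en-17-oate (9α-H; C8 not defined) | OCC[C@@H](C)CC[C@H]1C(C(=O)OCC)C(=O)C=C2C(C)(C)CCC[C@]12C
F3 | step 11 | ethyl 15-hydroxy-7-(trifluoromethanesulfonyloxy)labda-5,7-dien-17-oate | OCC[C@@H](C)CC[C@H]1C(C(=O)OCC)=C(OS(=O)(=O)C(F)(F)F)C=C2C(C)(C)CCC[C@]12C
F4 | step 11 | ethyl 15-hydroxylabda-5,7-dien-17-oate | OCC[C@@H](C)CC[C@H]1C(C(=O)OCC)=CC=C2C(C)(C)CCC[C@]12C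
F5 | step 11 | ethyl 15-hydroxylabd-6-en-17-oate (5α-H; C8 not defined) | OCC[C@@H](C)CC[C@H]1C(C(=O)OCC)C=C[C@H]2C(C)(C)CCC[C@]12C
F6 | step 12 | ethyl 7,15-dihydroxylabdan-17-oate (C7 and C8 not defined) | OCC[C@@H](C)CC[C@H]1C(C(=O)OCC)C(O)C[C@H]2C(C)(C)CCC[C@]12C
F7 | step 12 | ethyl 7,15-diacetoxylabdan-17-oate (C7 and C8 not defined) | CC(=O)OCC[C@@H](C)CC[C@H]1C(C(=O)OCC)C(OC(C)=O)C[C@H]2C(C)(C)CCC[C@]12C
F8 | step 12 | ethyl 15-acetoxylabd-7-en-17-oate | CC(=O)OCC[C@@H](C)CC[C@H]1C(C(=O)OCC)=CC[C@H]2C(C)(C)CCC[C@]12C
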